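Readings and results were computed with constants of no real substance.

At early times the substrate runs ahead of the target: in the eta run at 10.0 s the substrate used, 43.3% of its charge, is more than the target formed, 3.9%. So before choosing between ochre and blue we write the balance of the substrate, the limiting reagent against 1.05 equiv of coupling partner: what is used is target plus what went elsewhere.

in all of them: coupling partner 1.05 equiv
- eta: substrate 3 mM; run made earlier
- zeta: substrate 4.5 mM; run made earlier
- ochre: substrate 2.0 mM; time 2.0 min
- blue: substrate 3.0 mM; time 3.0 min

| run | time / s | target / % | substrate / % |
|---|---|---|---|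
| eta | 10.0 | 3.9 | 56.7 |
| eta | 15.0 | 4.5 | 50.8 |
| eta | 40.0 | 8.7 | 37.6 |
| eta | 80.0 | 16.8 | 21.6 |
| zeta | 20.0 | 5.0 | 40.2 |
| zeta | 40.0 | 8.9 | 29.1 |
| zeta | 60.0 | 9.4 | 22.8 |
| zeta | 80.0 | 14.6 | 16.8 |

(scatter of a reading: 1 percentage point)

* the winner by amount of target, in percent of the substrate charged; "neither" if no more than 2 percentage points parts them (ochre / blue / neither)
* how much target is there at the end, in percent of the substrate charged: ochre
* how much target is there at the end, in percent of the substrate charged: blue

- where the amount of substrate changes, what is given in equivalents or mol% on it follows

The last readings give 3.67 in eta and 4.70 in zeta for the quantity we carry, the loss ratio ρ, substrate used otherwise than to target per target formed, so that target is the substrate used divided by 1 + ρ. Between the two runs ρ climbs by 0.688 mM⁻¹, and on that line ochre has 2.98, while blue is the eta charge run longer. The substrate in eta decays at 0.0139 s⁻¹ over its last two readings, which on eta's curve leaves 5.40% at 3.0 min for blue. Ochre is charged lower and so lies on no curve we have, but at 80.0 s the substrate left in eta is more than in zeta, and the line through those two readings puts ochre at 24.8% at that time, which we carry on at the same decay constant, as an assumption, to an estimated 14.2% at 2.0 min. Our reckoning therefore gives 20.3% for blue and 21.6% for ochre, a gap of 1.3 percentage points, inside the margin of 2 points. We say neither, and we would charge ochre, which takes less time than blue.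

The forecast said 25% for ochre, 41% for blue and so blue: “Blue clearly wins, mainly because of its longer time.”

    target ⇌ isomer of the product (K = 0.110, k = 0.0461 s⁻¹)
    intermediate A → side product (k = 0.00136 s⁻¹)
    substrate ⇌ intermediate B (K = 0.130, k = 0.131 s⁻¹)
    substrate + coupling partner → intermediate A (k = 8.78 M⁻¹ s⁻¹)
    coupling partner + intermediate B ⇌ intermediate C (K = 910 M⁻¹, k = 238 M⁻¹ s⁻¹)
    substrate → target (k = 0.00518 s⁻¹)

The simulation gives 21.3% in ochre and 20.9% in blue, so neither, and with the substrate left there, 18% and 6.7%, our ratios give 20.6% and 20.0%. In ochre the substrate went to intermediate A 3.6 times as fast as to target at the start and 1.6 times as fast at 2.00 min; in blue, from 1.50 min to 3.00 min, target rose from 15.9% to 20.9% as substrate fell from 19.2% to 6.67%, with intermediate A at 57.0%.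

A neighbour of ochre charged with 0.80 mM of substrate is given ρ = 2.15 by the same line, and with 28.5% of its substrate left that gives 22.7% of target; the simulation gives 28.0%, more than the line gives.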